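The numbers belong to no real substance; the rest is arithmetic.

Freeze the dissolved level first, then ask who takes the starting material there.

solid substrate 15 mM; enzyme 3.0 µM; time 10 d

    starting material + enzyme ⇌ complex (K1 = 27.5 M⁻¹, k1 = 1.67 × 10⁶ M⁻¹ h⁻¹)
    2 starting material → self-condensation product (k2 = 54.3 M⁻¹ h⁻¹)
    solid substrate ⇌ starting material, rate k3*(cs3 - [starting material]) while solid is left; crystals form when [starting material] > cs3 (cs3 = 13 mM, k3 = 1.35 h⁻¹)
    complex → enzyme + target (k4 = 1500 h⁻¹)

- the state of affairs at 10 d: stopped, and by what, or still going (for what has run out or reacted, a solid counts together with what of it has only dissolved) (forward and back rates have come level / it is still moving / no working catalyst is left / all of the solid substrate has reacted)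
- the target standing at 10 d, as a percentage of the solid substrate charged

- percentages count the solid substrate that a species holds: one self-condensation product counts as two
- two of one species on the left: rate k times its square, two consumed each time
- solid, in amounts per volume of the solution: solid substrate
- at the start none of the solid substrate is in solution
- what has only dissolved of solid substrate counts as not reacted
- the reaction counts as stopped when no species that holds the solid substrate changes by six tenths of a point or more over the second half of the time
- run time (flask): 10 d

Here is my own reckoning for this flask, with A for dissolved starting material and k for the self-condensation constant. Where does A sit while solid lasts? The enzyme's Michaelis constant, back plus turnover constant over forward constant, is Km = 37.3 mM. For A well below that, the enzyme is a pseudo-first-order drain, g = 0.121 h⁻¹. Balancing dissolving against both drains freezes A near Ap = 7.63 mM, which is below Km.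

Who takes it there? The enzyme draws 0.765 mM h⁻¹ of a feed of 7.25 mM h⁻¹, a share of 10.6%. Applied to the 7.37 mM that passes through, this reckons to 0.778 mM of target.

What happens once the solid is gone? Take the crossover concentration, the level where enzyme and self-condensation draw A equally: Ac = g/(2k) = 1.11 mM. Ap lies above Ac, so self-condensation leads at that level. The falling tail gives Ac ln(1 + Ap/Ac) = 2.29 mM of target. The total is 3.07 mM, or 20.5% of the charge. The tail's clock, 1/g = 8.26 h, is far shorter than 10 d, so I expect this flask to be over well before the end.

The forecast says all of the solid substrate has reacted and 20.6%, slightly above mine, holding that “only the low-concentration tail favours the enzyme”.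

The simulation gives all of the solid substrate has reacted and 20.8%. At 1.00 d this flask already holds 20.3% target and 79.2% self-condensation product. For the neighbour flask with 25 mM of solid substrate I keep Ap and Ac = 1.11 mM, so the same tail of 2.29 mM, while its plateau passes 17.4 mM, more than in this flask. That reckons to 4.13 mM of target, 16.5% of its charge. The neighbour flask stands at 16.8%.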